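**Retrosynthetic overview**
1. Target 19 ⇐ one-pot saponification of methyl ester/aryl pivalate 18 ⇐ C3=C4 dehydrogenation (DDQ) of chroman 17.
2. The pyran ring is the only ring formed (the arene is bought): O1–C8a by intramolecular Pd C–O coupling of the tertiary carbinol onto an aryl triflate (16), after C4–C4a is made by B-alkyl Suzuki coupling of the vinyl group of 10 with iodo-triflate 14 (from 2,3-dimethylhydroquinone).
3. Side chain of 10: the C2=C3 enoate by Wittig reaction of aldehyde 5 with α-homoprenyl ylide 9.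
4. Key C–C bond: the σ-bond joining the two isoprenoid units and the (E)-trisubstituted alkene of 5 form together in a Claisen [3,3] rearrangement of allyl vinyl ether 4; its allylic alcohol 3 comes from a singlet-oxygen ene reaction of (S)-linalool.
5. The single stereocentre is C-3 of (S)-linalool; none of its four bonds is broken at any stage.

Assumption: (S)-(+)-linalool (coriandrol) is bought in high enantiomeric purity; target C-2 is (S) and corresponds to C-3 of (S)-linalool with retention.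

**Route**

Step 1
Reactants: 1 (S)-(+)-linalool
Product: 3 (6S)-2,6-dimethylocta-1,7-diene-3,6-diol (C-3 epimer mixture), via secondary allylic hydroperoxide 2 (not isolated)
Conditions: O2, TPP (cat.), hν (white LED), CH2Cl2, 0 °C; then PPh3, 0 °C → rt
Reagents that add atoms: dioxygen O=O
Why: Schenck ene reaction of singlet oxygen at the trisubstituted alkene only (the vinyl group has no allylic hydrogen) gives, after PPh3 reduction, the isopropenyl carbinol; the new secondary carbinol centre forms as an unselected ~1:1 mixture that is erased in step 2, C-6 is untouched, and the regioisomeric tertiary allylic alcohol (about half the material) is removed by chromatography.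

Step 2
Reactants: 3 (6S)-2,6-dimethylocta-1,7-diene-3,6-diol
Product: 5 (4E,8S)-8-hydroxy-4,8-dimethyldeca-4,9-dienal, via allyl vinyl ether 4 (not isolated)
Conditions: ethyl vinyl ether (solvent), Hg(OAc)2 (cat.), NaOAc, reflux; concentrate; then PhMe, BHT, 135 °C (sealed tube)
Reagents that add atoms: ethyl vinyl ether C=COCC
Why: Hg(II)-catalysed transvinylation occurs at the secondary hydroxyl (tertiary carbinols exchange very poorly), and the allyl vinyl ether undergoes a Claisen [3,3]-sigmatropic rearrangement through a chair transition state with the side chain equatorial, forming the new C2–C3 σ-bond and the (4E)-alkene (about 9:1 E/Z, minor isomer removed after step 4) while converting the transient carbinol centre to sp2.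

Step 3
Reactants: 6 methyl (triphenyl-λ5-phosphanylidene)acetate; 7 5-bromo-2-methylpent-2-ene
Product: 9 methyl 6-methyl-2-(triphenyl-λ5-phosphanylidene)hept-5-enoate, via phosphonium bromide 8 (not isolated)
Conditions: NaI (cat.), MeCN, 80 °C; then aq. NaOH, CH2Cl2, 0 °C
Reagents that add atoms: none
Why: SN2 C-alkylation of the stabilised ester ylide by the primary homoallylic halide (iodide-catalysed) gives the phosphonium salt, which aqueous NaOH deprotonates to the α-substituted stabilised ylide.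

Step 4
Reactants: 5 (4E,8S)-8-hydroxy-4,8-dimethyldeca-4,9-dienal; 9 methyl 6-methyl-2-(triphenyl-λ5-phosphanylidene)hept-5-enoate
Product: 10 methyl (2E,6E,10S)-10-hydroxy-6,10-dimethyl-2-(4-methylpent-3-en-1-yl)dodeca-2,6,11-trienoate
Conditions: PhMe, 90 °C; AgNO3–SiO2 chromatography
Reagents that add atoms: none
Why: Wittig olefination with an α-substituted stabilised ylide places the ester trans to the aldehyde-derived chain, giving the (2E)-enoate (>95:5), and the free tertiary carbinol is inert.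

Step 5
Reactants: 11 2,3-dimethylbenzene-1,4-diol
Product: 12 4-hydroxy-2,3-dimethylphenyl 2,2-dimethylpropanoate
Conditions: PivCl (1.0 equiv), pyridine, CH2Cl2, −20 → 0 °C (diol and bis-ester recycled)
Reagents that add atoms: pivaloyl chloride CC(C)(C)C(=O)Cl
Why: Statistical mono-acylation of the symmetric hydroquinone differentiates the two oxygens with a group that survives the later phosphate and carbonate bases and falls off in the final saponification.

Step 6
Reactants: 12 4-hydroxy-2,3-dimethylphenyl 2,2-dimethylpropanoate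
Product: 13 4-hydroxy-5-iodo-2,3-dimethylphenyl 2,2-dimethylpropanoate
Conditions: NIS, TsOH (cat.), MeCN, 0 °C → rt, dark
Reagents that add atoms: N-iodosuccinimide O=C1CCC(=O)N1I
Why: Electrophilic aromatic iodination is directed ortho to the free phenol, whose para and other ortho positions are blocked, so iodine enters only at C-5.

Step 7
Reactants: 13 4-hydroxy-5-iodo-2,3-dimethylphenyl 2,2-dimethylpropanoate
Product: 14 5-iodo-2,3-dimethyl-4-[(trifluoromethanesulfonyl)oxy]phenyl 2,2-dimethylpropanoate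
Conditions: Tf2O, pyridine, CH2Cl2, 0 °C
Reagents that add atoms: trifluoromethanesulfonic anhydride O=S(=O)(OS(=O)(=O)C(F)(F)F)C(F)(F)F
Why: O-Sulfonylation turns the phenolic oxygen that will be replaced in the ring closure into a leaving group for palladium.

Step 8
Reactants: 10 methyl (2E,6E,10S)-10-hydroxy-6,10-dimethyl-2-(4-methylpent-3-en-1-yl)dodeca-2,6,11-trienoate; 14 5-iodo-2,3-dimethyl-4-[(trifluoromethanesulfonyl)oxy]phenyl 2,2-dimethylpropanoate
Product: 16 methyl (2E,6E,10S)-12-{3,4-dimethyl-5-[(2,2-dimethylpropanoyl)oxy]-2-[(trifluoromethanesulfonyl)oxy]phenyl}-10-hydroxy-6,10-dimethyl-2-(4-methylpent-3-en-1-yl)dodeca-2,6-dienoate, via B-alkyl-9-BBN adduct 15 (not isolated)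
Conditions: 9-BBN (2.2 equiv), THF, 0 °C → rt; then 14, PdCl2(dppf) (5 mol %), aq. K3PO4, DMF, 45 °C
Reagents that add atoms: none
Why: 9-BBN hydroborates only the monosubstituted vinyl group anti-Markovnikov, and the B-alkyl Suzuki–Miyaura coupling occurs at C–I in preference to C–OTf, forming the C4–C4a bond without touching the carbinol centre.

Step 9
Reactants: 16 methyl (2E,6E,10S)-12-{3,4-dimethyl-5-[(2,2-dimethylpropanoyl)oxy]-2-[(trifluoromethanesulfonyl)oxy]phenyl}-10-hydroxy-6,10-dimethyl-2-(4-methylpent-3-en-1-yl)dodeca-2,6-dienoate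
Product: 17 methyl (2E,6E)-9-{(2S)-6-[(2,2-dimethylpropanoyl)oxy]-2,7,8-trimethyl-3,4-dihydro-2H-chromen-2-yl}-6-methyl-2-(4-methylpent-3-en-1-yl)nona-2,6-dienoate
Conditions: Pd(OAc)2 (5 mol %), t-BuXPhos (7.5 mol %), Cs2CO3, PhMe, 80 °C
Reagents that add atoms: none
Why: Buchwald-type intramolecular Pd-catalysed C–O coupling (oxidative addition into C–OTf, alkoxide binding, reductive elimination) closes the six-membered ring through the carbinol oxygen, so no bond at the stereocentre is broken and the (S)-linalool centre becomes (2S) of the chroman.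

Step 10
Reactants: 17 methyl (2E,6E)-9-{(2S)-6-[(2,2-dimethylpropanoyl)oxy]-2,7,8-trimethyl-3,4-dihydro-2H-chromen-2-yl}-6-methyl-2-(4-methylpent-3-en-1-yl)nona-2,6-dienoate
Product: 18 methyl (2E,6E)-9-{(2S)-6-[(2,2-dimethylpropanoyl)oxy]-2,7,8-trimethyl-2H-chromen-2-yl}-6-methyl-2-(4-methylpent-3-en-1-yl)nona-2,6-dienoate
Conditions: DDQ (1.3 equiv), 1,4-dioxane, 90 °C, dark
Reagents that add atoms: none
Why: DDQ dehydrogenation: hydride abstraction from benzylic C-4 (cation stabilised by the ortho ring oxygen and para methyl) and loss of H-3 gives the 2H-chromene, while quaternary C-2, the isolated alkenes and the enoate are much less reactive.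

Step 11
Reactants: 18 methyl (2E,6E)-9-{(2S)-6-[(2,2-dimethylpropanoyl)oxy]-2,7,8-trimethyl-2H-chromen-2-yl}-6-methyl-2-(4-methylpent-3-en-1-yl)nona-2,6-dienoate
Product: 19 (2E,6E)-9-[(2S)-6-hydroxy-2,7,8-trimethyl-2H-chromen-2-yl]-6-methyl-2-(4-methylpent-3-en-1-yl)nona-2,6-dienoic acid
Conditions: LiOH·H2O (6 equiv), THF/MeOH/H2O (degassed), 45 °C, dark; then 1 M HCl, 0 °C
Reagents that add atoms: lithium hydroxide [Li+].[OH-]
Why: Saponification (BAc2) cleaves the methyl ester and the aryl pivalate in one operation without affecting the alkenes or the quaternary stereocentre; air and light are excluded because the chromenol phenolate is oxidisable and 2H-chromenes are photolabile.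

**Compound list**
1 | (S)-(+)-linalool, (3S)-3,7-dimethylocta-1,6-dien-3-ol | CC(C)=CCC[C@](C)(O)C=C | starting material
2 | (3S)-6-hydroperoxy-3,7-dimethylocta-1,7-dien-3-ol (C-6 epimers) | C=C(C)C(OO)CC[C@](C)(O)C=C | intermediate
3 | (6S)-2,6-dimethylocta-1,7-diene-3,6-diol (C-3 epimers) | C=C(C)C(O)CC[C@](C)(O)C=C | intermediate
4 | (3S)-6-(ethenyloxy)-3,7-dimethylocta-1,7-dien-3-ol (C-6 epimers) | C=COC(CC[C@](C)(O)C=C)C(C)=C | intermediate
5 | (4E,8S)-8-hydroxy-4,8-dimethyldeca-4,9-dienal | O=CCC/C(C)=C/CC[C@](C)(O)C=C | intermediate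
6 | methyl (triphenyl-λ5-phosphanylidene)acetate | COC(=O)C=P(c1ccccc1)(c1ccccc1)c1ccccc1 | starting material
7 | 5-bromo-2-methylpent-2-ene | CC(C)=CCCBr | starting material
8 | (1-methoxy-6-methyl-1-oxohept-5-en-2-yl)triphenylphosphonium bromide (racemic) | COC(=O)C(CCC=C(C)C)[P+](c1ccccc1)(c1ccccc1)c1ccccc1.[Br-] | intermediate
9 | methyl 6-methyl-2-(triphenyl-λ5-phosphanylidene)hept-5-enoate | COC(=O)C(CCC=C(C)C)=P(c1ccccc1)(c1ccccc1)c1ccccc1 | intermediate
10 | methyl (2E,6E,10S)-10-hydroxy-6,10-dimethyl-2-(4-methylpent-3-en-1-yl)dodeca-2,6,11-trienoate | COC(=O)/C(CCC=C(C)C)=C/CC/C(C)=C/CC[C@](C)(O)C=C | intermediate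
11 | 2,3-dimethylbenzene-1,4-diol | Cc1c(O)ccc(O)c1C | starting material
12 | 4-hydroxy-2,3-dimethylphenyl 2,2-dimethylpropanoate | CC(C)(C)C(=O)Oc1ccc(O)c(C)c1C | intermediate
13 | 4-hydroxy-5-iodo-2,3-dimethylphenyl 2,2-dimethylpropanoate | CC(C)(C)C(=O)Oc1cc(I)c(O)c(C)c1C | intermediate
14 | 5-iodo-2,3-dimethyl-4-[(trifluoromethanesulfonyl)oxy]phenyl 2,2-dimethylpropanoate | CC(C)(C)C(=O)Oc1cc(I)c(OS(=O)(=O)C(F)(F)F)c(C)c1C | intermediate
15 | methyl (2E,6E)-12-(9-borabicyclo[3.3.1]nonan-9-yl)-10-hydroxy-6,10-dimethyl-2-(4-methylpent-3-en-1-yl)dodeca-2,6-dienoate, carbinol centre as in 10 (formally 10R because B ranks below C) | COC(=O)/C(CCC=C(C)C)=C/CC/C(C)=C/CC[C@](C)(O)CCB1C2CCCC1CCC2 | intermediate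
16 | methyl (2E,6E,10S)-12-{3,4-dimethyl-5-[(2,2-dimethylpropanoyl)oxy]-2-[(trifluoromethanesulfonyl)oxy]phenyl}-10-hydroxy-6,10-dimethyl-2-(4-methylpent-3-en-1-yl)dodeca-2,6-dienoate | COC(=O)/C(CCC=C(C)C)=C/CC/C(C)=C/CC[C@](C)(O)CCc1cc(OC(=O)C(C)(C)C)c(C)c(C)c1OS(=O)(=O)C(F)(F)F | intermediate
17 | methyl (2E,6E)-9-{(2S)-6-[(2,2-dimethylpropanoyl)oxy]-2,7,8-trimethyl-3,4-dihydro-2H-chromen-2-yl}-6-methyl-2-(4-methylpent-3-en-1-yl)nona-2,6-dienoate | COC(=O)/C(CCC=C(C)C)=C/CC/C(C)=C/CC[C@@]1(C)CCc2cc(OC(=O)C(C)(C)C)c(C)c(C)c2O1 | intermediate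
18 | methyl (2E,6E)-9-{(2S)-6-[(2,2-dimethylpropanoyl)oxy]-2,7,8-trimethyl-2H-chromen-2-yl}-6-methyl-2-(4-methylpent-3-en-1-yl)nona-2,6-dienoate | COC(=O)/C(CCC=C(C)C)=C/CC/C(C)=C/CC[C@@]1(C)C=Cc2cc(OC(=O)C(C)(C)C)c(C)c(C)c2O1 | intermediate
19 | (2E,6E)-9-[(2S)-6-hydroxy-2,7,8-trimethyl-2H-chromen-2-yl]-6-methyl-2-(4-methylpent-3-en-1-yl)nona-2,6-dienoic acid (CNP0158414.1) | CC(C)=CCC/C(=C\CC/C(C)=C/CC[C@@]1(C)C=Cc2cc(O)c(C)c(C)c2O1)C(=O)O | target

**Step count and risks**

Total step count: 11. Longest linear sequence: 7 steps (1 → 3 → 5 → 10 → 16 → 17 → 18 → 19; the arene branch 11 → 14 → 19 is also 7).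

Three steps most likely to fail:

Step 2 (transvinylation/Claisen on a diol). The risks are partial vinylation of the tertiary carbinol, which would then rearrange and destroy that material, and only about 9:1 E/Z. The fallback drops the rearrangement and homologates the E-methyl group of linalool directly. Setting out from 1, SeO2 (cat.)/t-BuOOH allylic oxidation with NaBH4 work-up gives (2E,6S)-2,6-dimethylocta-2,7-diene-1,6-diol F1. CBr4/PPh3 converts only the primary allylic hydroxyl into (3S,6E)-8-bromo-3,7-dimethylocta-1,6-dien-3-ol F2. SN2 alkylation with the lithium aza-enolate of acetaldehyde N-tert-butylimine (2.2 equiv, THF, −78 °C) gives (3S,6E)-10-(tert-butylimino)-3,7-dimethyldeca-1,6-dien-3-ol F3, which aqueous oxalic acid hydrolyses to 5, where the route is rejoined.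

Step 9 (Pd C–O coupling at a di-ortho-substituted aryl triflate with a tertiary alkoxide). The risks are sulfonyl transfer or hydrolysis of the triflate and slow oxidative addition. The fallback changes the ring-closing manifold to a copper-mediated Ullmann etherification of an aryl bromide. Setting out from 16, Ru-catalysed triflate-to-bromide exchange ([Cp*Ru(MeCN)3]OTf, LiBr, DMI, 100 °C) gives methyl (2E,6E,10S)-12-{2-bromo-3,4-dimethyl-5-[(2,2-dimethylpropanoyl)oxy]phenyl}-10-hydroxy-6,10-dimethyl-2-(4-methylpent-3-en-1-yl)dodeca-2,6-dienoate F4. CuI/3,4,7,8-tetramethyl-1,10-phenanthroline/Cs2CO3 (PhMe, 110 °C) then forms the O–aryl bond through the carbinol oxygen, again with retention, and returns to 17.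

Step 10 (DDQ dehydrogenation of a 6-acyloxychroman in the presence of three other alkenes). The risks are sluggish hydride abstraction and allylic over-oxidation. The fallback brings the C3=C4 double bond in with the coupling step instead of oxidising late. Setting out from 10 and 14, a C–I-selective Heck reaction (Pd(OAc)2, Bu4NCl, NaHCO3, DMF, 60 °C) gives methyl (2E,6E,10S,11E)-12-{3,4-dimethyl-5-[(2,2-dimethylpropanoyl)oxy]-2-[(trifluoromethanesulfonyl)oxy]phenyl}-10-hydroxy-6,10-dimethyl-2-(4-methylpent-3-en-1-yl)dodeca-2,6,11-trienoate F5. Visible-light triplet-sensitised E→Z isomerisation of the styrenyl alkene (Ir(ppy)3, blue LEDs, MeCN, rt) gives methyl (2E,6E,10S,11Z)-12-{3,4-dimethyl-5-[(2,2-dimethylpropanoyl)oxy]-2-[(trifluoromethanesulfonyl)oxy]phenyl}-10-hydroxy-6,10-dimethyl-2-(4-methylpent-3-en-1-yl)dodeca-2,6,11-trienoate F6. The Pd-catalysed C–O coupling conditions of step 9 then close the cis-alkenyl carbinol directly to chromene 18, where the route is rejoined.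

**Further compounds**
F1 | step 2 | (2E,6S)-2,6-dimethylocta-2,7-diene-1,6-diol | OC/C(C)=C/CC[C@](C)(O)C=C
F2 | step 2 | (3S,6E)-8-bromo-3,7-dimethylocta-1,6-dien-3-ol | BrC/C(C)=C/CC[C@](C)(O)C=C
F3 | step 2 | (3S,6E)-10-(tert-butylimino)-3,7-dimethyldeca-1,6-dien-3-ol | CC(C)(C)N=CCC/C(C)=C/CC[C@](C)(O)C=C
F4 | step 9 | methyl (2E,6E,10S)-12-{2-bromo-3,4-dimethyl-5-[(2,2-dimethylpropanoyl)oxy]phenyl}-10-hydroxy-6,10-dimethyl-2-(4-methylpent-3-en-1-yl)dodeca-2,6-dienoate | COC(=O)/C(CCC=C(C)C)=C/CC/C(C)=C/CC[C@](C)(O)CCc1cc(OC(=O)C(C)(C)C)c(C)c(C)c1Br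
F5 | step 10 | methyl (2E,6E,10S,11E)-12-{3,4-dimethyl-5-[(2,2-dimethylpropanoyl)oxy]-2-[(trifluoromethanesulfonyl)oxy]phenyl}-10-hydroxy-6,10-dimethyl-2-(4-methylpent-3-en-1-yl)dodeca-2,6,11-trienoate | COC(=O)/C(CCC=C(C)C)=C/CC/C(C)=C/CC[C@](C)(O)/C=C/c1cc(OC(=O)C(C)(C)C)c(C)c(C)c1OS(=O)(=O)C(F)(F)F
F6 | step 10 | methyl (2E,6E,10S,11Z)-12-{3,4-dimethyl-5-[(2,2-dimethylpropanoyl)oxy]-2-[(trifluoromethanesulfonyl)oxy]phenyl}-10-hydroxy-6,10-dimethyl-2-(4-methylpent-3-en-1-yl)dodeca-2,6,11-trienoate | COC(=O)/C(CCC=C(C)C)=C/CC/C(C)=C/CC[C@](C)(O)/C=C\c1cc(OC(=O)C(C)(C)C)c(C)c(C)c1OS(=O)(=O)C(F)(F)F
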